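**Assumption:** the target SMILES has no stereocentre and no stereodescriptor. The target is achiral (the oxepine tub inverts freely, both ring alkenes are fixed by the rings), so no enantiocontrol is needed.

## Retrosynthetic overview

1. Target ⇐ ring-A aryl bromide of the bis-silylated pentacycle (C–prenyl bond by Pd coupling, then desilylation).
2. 2H-Pyran (last ring) ⇐ oxa-6π closure of the dienone from a dibenzo[b,f]oxepin-10(11H)-one and prenal; the ketone oxygen becomes the pyran oxygen.
3. Ring-A bromide ⇐ bromination of that ketone; the carbonyl deactivates ring B, so only the CH2-side ring reacts.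
4. Oxepinone (7-ring) ⇐ one-carbon insertion into one of the two equivalent C9–aryl bonds of a C2v-symmetric 3,6-bis(silyloxy)xanthone (key step, 6→7 ring expansion, symmetry broken).
5. Xanthone (first ring) ⇐ cyclodehydration of 2,2',4,4'-tetrahydroxybenzophenone, a bulk UV absorber.

## Route

**Step 1**
Reactants: 1, 2,2',4,4'-tetrahydroxybenzophenone
Product: 2, 3,6-dihydroxy-9H-xanthen-9-one
Conditions: H2O, 200 °C, sealed autoclave
Reagents that add atoms: none
Why: Thermal cyclodehydration (intramolecular addition–elimination of one ortho-OH onto the carbonyl-activated ortho carbon of the other ring) gives the symmetric xanthone; no stereocentre is involved.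

**Step 2**
Reactants: 2, 3,6-dihydroxy-9H-xanthen-9-one; 3, tert-butyldimethylsilyl chloride
Product: 4, 3,6-bis[(tert-butyldimethylsilyl)oxy]-9H-xanthen-9-one
Conditions: TBSCl (2.4 eq), imidazole, DMF, rt
Reagents that add atoms: TBSCl, CC(C)(C)[Si](C)(C)Cl
Why: Standard phenol silylation; it removes the acidic OH groups so the xanthone carbonyl can accept a carbon nucleophile.

**Step 3 (key step)**
Reactants: 4, 3,6-bis(TBS-oxy)xanthone; 5, dibromomethane
Product: 6, 3,7-bis[(tert-butyldimethylsilyl)oxy]dibenzo[b,f]oxepin-10(11H)-one (C10 carbonyl on the ring bearing the 7-OTBS, C11 CH2 on the ring bearing the 3-OTBS)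
Conditions: CH2Br2, LiTMP, THF, −78 °C; add 4; then n-BuLi, −78 → −20 °C; AcOH quench at low temperature
Reagents that add atoms: dibromomethane, BrCBr (supplies the CH2 carbon)
Why: Proposed new method: LiCHBr2 adds to C9 (as it does to esters), Br/Li exchange gives the β-oxido carbenoid Ar2C(OLi)–CHBrLi, and loss of LiBr with a 1,2-aryl shift gives the lithium enolate of the 7-ring ketone; the two aryl groups are equivalent, so either migration gives the same product; the closest known reaction is the dibromomethyllithium (β-oxido carbenoid, Tiffeneau–Demjanov-type) ring enlargement of cycloalkanones, not yet shown on xanthones.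

**Step 4**
Reactants: 6, bis-TBS dibenzoxepinone; 7, N-bromosuccinimide
Product: 8, 2-bromo-3,7-bis[(tert-butyldimethylsilyl)oxy]dibenzo[b,f]oxepin-10(11H)-one (Br on the CH2-side ring, ortho to its OTBS and para to the ring oxygen O5)
Conditions: NBS (1.0 eq), MeCN, −20 → 0 °C, dark, no acid
Reagents that add atoms: NBS, O=C1CCC(=O)N1Br
Why: Electrophilic aromatic bromination goes to ring A because ring B is deactivated by the conjugated ketone, and to C2 because C4 lies between two oxygens and is shielded by the silyl group; neutral, dark conditions are chosen so the C11 methylene is not brominated.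

**Step 5**
Reactants: 8, bromo ketone; 9, 3-methylbut-2-enal (prenal)
Product: 10, bis-TBS bromo pentacycle: 2,2-dimethyl-2H-pyran fused across C10=C11 of the dibenzo[b,f]oxepine, pyran O on C10 (former carbonyl carbon, ring-B side), pyran C4 on C11 (ring-A side, the ring carrying Br)
Conditions: LiHMDS, THF, −78 °C; prenal; MsCl, Et3N, −78 → 0 °C; then DBU, PhMe, 80 °C (one pot)
Reagents that add atoms: prenal, CC(C)=CC=O (all five carbons; its oxygen is lost as mesylate/water)
Why: Directed aldol, E1cB elimination to the 11-(3-methylbut-2-enylidene) ketone, base-mediated E/Z equilibration through the trienolate, and oxa-6π electrocyclisation of the Z-dienone (Knoevenagel-type condensation/oxa-6π sequence) give the gem-dimethyl 2H-pyran, the same valence isomer as the natural product.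

**Step 6**
Reactants: 10, bis-TBS bromo pentacycle; 11, 3-methylbut-2-enylboronic acid pinacol ester
Product: 12, target
Conditions: prenyl-Bpin (2 eq), Pd(OAc)2 / bulky di-tert-butylbiarylphosphine (tBuXPhos class, selected for linear selectivity), aq. K3PO4, THF, 40 °C; then TBAF, AcOH buffer, 0 °C → rt, same pot, under Ar
Reagents that add atoms: prenyl-Bpin, CC(C)=CCB1OC(C)(C)C(C)(C)O1 (supplies the C5 prenyl group)
Why: Suzuki–Miyaura allyl–aryl coupling in which ligand choice steers reductive elimination to the primary (α, linear) terminus, followed by fluoride cleavage of both aryl silyl ethers; the base/fluoride conditions leave the prenyl group and the dienol-ether pyran intact.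

## Compound list

1 | 2,2',4,4'-tetrahydroxybenzophenone | O=C(c1ccc(O)cc1O)c1ccc(O)cc1O | starting material
2 | 3,6-dihydroxy-9H-xanthen-9-one | O=C1c2ccc(O)cc2Oc2cc(O)ccc12 | intermediate
3 | tert-butyldimethylsilyl chloride | CC(C)(C)[Si](C)(C)Cl | starting material
4 | 3,6-bis(TBS-oxy)-9H-xanthen-9-one | O=C1c2ccc(O[Si](C)(C)C(C)(C)C)cc2Oc2cc(O[Si](C)(C)C(C)(C)C)ccc12 | intermediate
5 | dibromomethane | BrCBr | starting material
6 | 3,7-bis(TBS-oxy)dibenzo[b,f]oxepin-10(11H)-one | O=C1Cc2ccc(O[Si](C)(C)C(C)(C)C)cc2Oc2cc(O[Si](C)(C)C(C)(C)C)ccc12 | intermediate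
7 | N-bromosuccinimide | O=C1CCC(=O)N1Br | starting material
8 | 2-bromo-3,7-bis(TBS-oxy)dibenzo[b,f]oxepin-10(11H)-one | O=C1Cc2cc(Br)c(O[Si](C)(C)C(C)(C)C)cc2Oc2cc(O[Si](C)(C)C(C)(C)C)ccc12 | intermediate
9 | 3-methylbut-2-enal (prenal) | CC(C)=CC=O | starting material
10 | bis-TBS bromo pentacycle (des-prenyl, bromo analogue of the target) | Brc1cc2c(cc1O[Si](C)(C)C(C)(C)C)Oc1cc(O[Si](C)(C)C(C)(C)C)ccc1C1=C2C=CC(C)(C)O1 | intermediate
11 | 3-methylbut-2-enylboronic acid pinacol ester | CC(C)=CCB1OC(C)(C)C(C)(C)O1 | starting material
12 | target | CC(C)=CCc1cc2c(cc1O)Oc1cc(O)ccc1C1=C2C=CC(C)(C)O1 | target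

## Summary

Total steps: 6 (step 6 is a one-pot coupling/desilylation). Longest linear sequence: 6.

Steps most likely to fail, with fallbacks:

1. **Step 3 (carbenoid ring expansion of a deactivated xanthone).** LiCHBr2 may add poorly, or the carbenoid may decompose without aryl shift. Fallback: add MeMgBr to 4 and dehydrate to the 9-methylenexanthene, then carry out an iodine(III) oxidative 1,2-aryl shift with PhI(OH)OTs in MeOH to reach the same ketone 6 (cationic route, one extra step).
2. **Step 5 (condensation and 6π closure).** Retro-aldol, prenal self-condensation, or a dienone that does not close are the risks. Fallback: C11-prenylate the enolate of 8 with prenyl bromide, then effect DDQ dehydrogenative oxa-cyclisation of the α-prenyl ketone, so the pyran is formed by oxidation instead of condensation.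
3. **Step 6 (linear versus branched prenyl transfer on a hindered, electron-rich aryl bromide).** Fallback: Br/Li exchange on 10 (t-BuLi, −78 °C), transmetalation to the aryl cuprate and SN2 alkylation with prenyl bromide, followed by a separate TBAF desilylation.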